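Numbering is that of labdane (ring A = C1–C5, C10; ring B = C5–C10; C17 = methyl on C8, C20 = methyl on C10). Retrosynthetic cuts, in order: O15–Si and the C7 acetate; C8–C17 (MeMgBr on an 8-ketone); C9–C11 (side-chain organolithium on a C9 ketone, then oxidative 1,3-transposition of oxygen to C7); last, ring A at C1–C10 and C2–C3.
Forward: ring B comes first, as a cyclohexenone cut out of (R)-carvone; ring A is closed onto it in one pot; the C11–C16 chain is then joined at C9; C7 and C8 are oxygenated and methylated last.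
Enabling feature: ring A of the target is a bare cyclohexane held between the quaternary carbons C4 (gem-dimethyl) and C10. A C3 aldehyde on C4 therefore cannot enolize, and C10 is alpha to a C9 carbonyl. A C10 enolate, a vinylphosphonium salt (C1 electrophilic, C2 nucleophilic after addition) and the C3 aldehyde close ring A by Michael addition and Wittig olefination; the C2=C3 alkene left behind is simply hydrogenated.
Stereochemistry: C5 from (R)-carvone (its isopropenyl group at C7 directs the conjugate addition anti and is then excised); C10 anti to the C5 substituent from a planar enolate, so both C10 epimers converge; C9 by axial protonation (also the thermodynamic epimer); C7 by axial hydride; C8 by equatorial Grignard attack; 13E from a commercial (E)-enynol.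

Key step: step 3

Step 1
Reactants: 1 (R)-carvone; 2 trimethyl[(2-methylprop-1-en-1-yl)oxy]silane
Product: 4 (2RS,3R,5R)-2-methyl-3-(2-methyl-1-oxopropan-2-yl)-5-(prop-1-en-2-yl)cyclohexan-1-one, via silyl enol ether 3 (not isolated)
Conditions: Tf2NH (5 mol %), CH2Cl2, −78 → −40 °C; then 1 M HCl, THF, 0 °C
Reagents that add atoms: none
Why: Mukaiyama–Michael addition, in which the silyl-activated enone is attacked axially at its beta carbon anti to the isopropenyl group, setting the future C5 stereocenter and forming the quaternary C4 with its non-enolizable aldehyde; the C2 epimer mixture is of no consequence.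

Step 2
Reactants: 4 (2RS,3R,5R)-2-methyl-3-(2-methyl-1-oxopropan-2-yl)-5-(prop-1-en-2-yl)cyclohexan-1-one
Product: 6 (5R,6RS)-6-methyl-5-(2-methyl-1-oxopropan-2-yl)cyclohex-2-en-1-one, via methoxy hydroperoxide 5 (not isolated)
Conditions: O3, CH2Cl2/MeOH, −78 °C; then Cu(OAc)2·H2O, FeSO4·7H2O, MeOH, −20 °C → rt
Reagents that add atoms: none
Why: Criegee ozonolysis in methanol followed by Schreiber fragmentation (divalent iron cleaves the O–O bond, the alkoxy radical expels methyl acetate, Cu(OAc)2 oxidises the ring radical to the conjugated alkene), as in the known conversion of dihydrocarvone into 6-methylcyclohex-2-enone; the directing group is removed and the enone needed later is left.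

Step 3
Reactants: 6 (5R,6RS)-6-methyl-5-(2-methyl-1-oxopropan-2-yl)cyclohex-2-en-1-one; 7 triphenyl(vinyl)phosphonium bromide
Product: 10 (4aS,8aS)-5,5,8a-trimethyl-4a,5,8,8a-tetrahydronaphthalen-1(4H)-one, via lithium enolate 8 (not isolated), via phosphorus ylide 9 (not isolated)
Conditions: lithium 2,2,6,6-tetramethylpiperidide (1.05 equiv), THF, −78 °C; then 7, THF/DMPU, −78 °C → rt
Reagents that add atoms: none
Why: The amide base removes the only alpha' proton (C10–H) of 6 to give the cross-conjugated enolate 8, which adds through C10 to the beta carbon (C1) of the vinylphosphonium salt; the ylide 9 thus formed at C2 attacks the C3 aldehyde and collapses through an oxaphosphetane to the C2=C3 alkene and Ph3PO. The closest known reaction type is the Schweizer vinylphosphonium annulation (Michael addition followed by intramolecular Wittig olefination), used here as a formal [4+2] assembly of a cyclohexene from an enolate, a two-carbon linchpin and a carbonyl group. Ring A closes in the Wittig event by 6-exo-trig attack of C2 on the aldehyde carbon C3, which can only give the cis alkene in the ring. The new quaternary stereocenter C10 is controlled by the adjacent C5: the bulky C(CH3)2CHO group sits pseudoaxial on the enolate half-chair and the salt enters from the opposite face, so C1 ends trans to C4 (trans ring fusion, 10β-methyl), and because the enolate is planar both C10 epimers of 6 converge on one product. The step needs alpha' rather than gamma deprotonation (kinetic, non-nucleophilic amide at low temperature), C- rather than O-alkylation (O-adducts of the salt revert) and olefination of the aldehyde rather than the ring ketone (the aldehyde is more electrophilic, cannot enolize because C4 is quaternary, and is the only carbonyl within reach of a six-membered closure).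

Step 4
Reactants: 11 (2E)-3-methylpent-2-en-4-yn-1-ol
Product: 12 {[(2E)-3-methylpent-2-en-4-yn-1-yl]oxy}tri(propan-2-yl)silane
Conditions: chlorotri(propan-2-yl)silane, imidazole, DMF, rt
Reagents that add atoms: chlorotri(propan-2-yl)silane, CC(C)[Si](Cl)(C(C)C)C(C)C
Why: Standard silylation of the primary allylic alcohol; the triisopropylsilyl ether should survive the organolithium, chromate, alkaline peroxide, methoxide, mild aqueous acid and Grignard conditions that follow.

Step 5
Reactants: 12 {[(2E)-3-methylpent-2-en-4-yn-1-yl]oxy}tri(propan-2-yl)silane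
Product: 13 {[(2E)-3-methylpenta-2,4-dien-1-yl]oxy}tri(propan-2-yl)silane
Conditions: H2 (1 atm), Pd/CaCO3 poisoned with Pb(OAc)2, quinoline, hexane, rt
Reagents that add atoms: none
Why: Semihydrogenation of the terminal alkyne over lead-poisoned palladium (Lindlar reduction) stops at the diene and leaves the E trisubstituted alkene untouched.

Step 6
Reactants: 13 {[(2E)-3-methylpenta-2,4-dien-1-yl]oxy}tri(propan-2-yl)silane
Product: 15 {[(2E)-5-iodo-3-methylpent-2-en-1-yl]oxy}tri(propan-2-yl)silane, via alkylborane 14 (not isolated)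
Conditions: 9-BBN, THF, 0 °C → rt; then NaOMe, I2, MeOH/THF, 0 °C
Reagents that add atoms: iodine, II
Why: Anti-Markovnikov hydroboration of the monosubstituted end of the diene (the trisubstituted alkene is too hindered for 9-BBN) and base-induced iodinolysis of the primary B–C bond should give the homoallylic iodide with the E alkene intact.

Step 7
Reactants: 15 {[(2E)-5-iodo-3-methylpent-2-en-1-yl]oxy}tri(propan-2-yl)silane; 10 (4aS,8aS)-5,5,8a-trimethyl-4a,5,8,8a-tetrahydronaphthalen-1(4H)-one
Product: 17 15-[tri(propan-2-yl)silyloxy]-17-norlabda-2,7,13E-trien-9-ol (C9 epimers), via organolithium 16 (not isolated)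
Conditions: 15, t-BuLi (2.1 equiv), Et2O/pentane, −78 °C; then 10, −78 → −30 °C; H2O
Reagents that add atoms: none
Why: Iodine–lithium exchange gives the homoallylic organolithium, which adds 1,2 to the C9 ketone (no alpha proton, C10 being quaternary); the new carbinol center, expected from attack anti to the C10 methyl, is destroyed in step 8 and its configuration does not matter.

Step 8
Reactants: 17 15-[tri(propan-2-yl)silyloxy]-17-norlabda-2,7,13E-trien-9-ol
Product: 18 15-[tri(propan-2-yl)silyloxy]-17-norlabda-2,8,13E-trien-7-one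
Conditions: [C5H5NH][CrO3Cl] (2 equiv), NaOAc, 4 Å molecular sieves, CH2Cl2, rt
Reagents that add atoms: pyridinium chlorochromate, [O-][Cr](=O)(=O)Cl.c1cc[nH+]cc1
Why: Dauben–Babler oxidative transposition, in which the chromate ester of the tertiary allylic alcohol shifts [3,3] to C7 and is oxidised to the enone, moving oxygen from C9 to C7 and the alkene to C8=C9.

Step 9
Reactants: 18 15-[tri(propan-2-yl)silyloxy]-17-norlabda-2,8,13E-trien-7-one
Product: 19 15-[tri(propan-2-yl)silyloxy]-17-norlabda-8,13E-dien-7-one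
Conditions: H2 (1 atm), RhCl(PPh3)3 (5 mol %), benzene, rt
Reagents that add atoms: none
Why: Homogeneous hydrogenation with RhCl(PPh3)3 should reduce only the cis-disubstituted C2=C3 alkene of ring A, since the rate falls steeply with substitution and the conjugated C8=C9 and the C13=C14 alkenes are both trisubstituted.

Step 10
Reactants: 19 15-[tri(propan-2-yl)silyloxy]-17-norlabda-8,13E-dien-7-one
Product: 20 8,9-epoxy-15-[tri(propan-2-yl)silyloxy]-17-norlabd-13E-en-7-one (epoxide epimers)
Conditions: 30% aq. H2O2, NaOH, MeOH, 0 °C → rt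
Reagents that add atoms: hydrogen peroxide, OO
Why: Weitz–Scheffer nucleophilic epoxidation touches only the electron-poor C8=C9 bond; a fully substituted beta carbon next to an angular quaternary carbon is the situation of steroidal 4-en-3-ones, which epoxidise well, and either epoxide face serves.

Step 11
Reactants: 20 8,9-epoxy-15-[tri(propan-2-yl)silyloxy]-17-norlabd-13E-en-7-one
Product: 22 8-methoxy-15-[tri(propan-2-yl)silyloxy]-17-norlabda-8,13E-dien-7-one, via hydroxy methoxy ketone 21 (not isolated)
Conditions: NaOMe, MeOH, 50 °C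
Reagents that add atoms: sodium methoxide, [Na+].[O-]C
Why: SN2 opening of the alpha,beta-epoxy ketone by methoxide at the alpha carbon C8, then E1cB loss of water from the beta-hydroxy ketone 21, should give the 2-methoxy enone, as in the conversion of steroidal 4,5-epoxy-3-ketones into 4-substituted 4-en-3-ones; C8 and C9 become trigonal again.

Step 12
Reactants: 22 8-methoxy-15-[tri(propan-2-yl)silyloxy]-17-norlabda-8,13E-dien-7-one
Product: 24 7β-hydroxy-15-[tri(propan-2-yl)silyloxy]-17-norlabd-13E-en-8-one (9α-H), via allylic alcohol 23 (not isolated)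
Conditions: NaBH4, CeCl3·7H2O, MeOH, −40 °C; then oxalic acid, THF/H2O, rt
Reagents that add atoms: water, O
Why: Luche 1,2-reduction delivers hydride axially to C7 from the alpha face to give the equatorial 7β-alcohol (as 4-en-3-ones give 3β-ols), and mild acid hydrolysis of the enol ether protonates C9 axially from the alpha face, so the side chain stays equatorial (9α-H, also the thermodynamic epimer next to the new C8 ketone).

Step 13
Reactants: 24 7β-hydroxy-15-[tri(propan-2-yl)silyloxy]-17-norlabd-13E-en-8-one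
Product: 25 15-[tri(propan-2-yl)silyloxy]labd-13E-ene-7β,8β-diol (8α-methyl)
Conditions: MeMgBr (4 equiv), LaCl3·2LiCl (1 equiv), THF, −78 → 0 °C; H2O
Reagents that add atoms: methylmagnesium bromide, C[Mg]Br
Why: Grignard addition to the ketone chelated by the C7 alkoxide: the axial (beta) approach to C8 is blocked by the syn-axial C10 methyl, so methyl enters equatorially from the alpha face and the new hydroxyl is axial (8β-OH, 8α-CH3, cis to O7); LaCl3·2LiCl suppresses enolisation toward C9.

Step 14
Reactants: 25 15-[tri(propan-2-yl)silyloxy]labd-13E-ene-7β,8β-diol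
Product: 26 7β-acetoxy-15-[tri(propan-2-yl)silyloxy]labd-13E-en-8β-ol
Conditions: Ac2O, pyridine, DMAP (cat.), CH2Cl2, 0 °C → rt
Reagents that add atoms: acetic anhydride, CC(=O)OC(C)=O
Why: Acylation is selective for the secondary equatorial 7β-hydroxyl; the axial tertiary 8β-hydroxyl, syn-axial to the C10 methyl, should not react.

Step 15
Reactants: 26 7β-acetoxy-15-[tri(propan-2-yl)silyloxy]labd-13E-en-8β-ol
Product: 27 7β-acetoxylabd-13E-ene-8β,15-diol, (5S,7S,8R,9R,10S)
Conditions: HF·pyridine, pyridine, THF, 0 °C → rt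
Reagents that add atoms: none
Why: Fluoride-assisted desilylation under buffered, non-basic conditions frees the primary allylic alcohol without acetyl migration to the neighbouring tertiary hydroxyl.

Compound list
1 | (R)-(−)-carvone, (5R)-2-methyl-5-(prop-1-en-2-yl)cyclohex-2-en-1-one | C=C(C)[C@@H]1CC=C(C)C(=O)C1 | starting material
2 | trimethyl[(2-methylprop-1-en-1-yl)oxy]silane | CC(C)=CO[Si](C)(C)C | starting material
3 | 2-methyl-2-[(1R,5R)-2-methyl-5-(prop-1-en-2-yl)-3-(trimethylsilyloxy)cyclohex-2-en-1-yl]propanal (not isolated) | C=C(C)[C@@H]1C[C@@H](C(C)(C)C=O)C(C)=C(O[Si](C)(C)C)C1 | intermediate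
4 | (2RS,3R,5R)-2-methyl-3-(2-methyl-1-oxopropan-2-yl)-5-(prop-1-en-2-yl)cyclohexan-1-one | C=C(C)[C@@H]1C[C@@H](C(C)(C)C=O)C(C)C(=O)C1 | intermediate
5 | (2RS,3R,5R)-5-(1-hydroperoxy-1-methoxyethyl)-2-methyl-3-(2-methyl-1-oxopropan-2-yl)cyclohexan-1-one (not isolated) | COC(C)(OO)[C@@H]1C[C@@H](C(C)(C)C=O)C(C)C(=O)C1 | intermediate
6 | (5R,6RS)-6-methyl-5-(2-methyl-1-oxopropan-2-yl)cyclohex-2-en-1-one | O=CC(C)(C)[C@@H]1CC=CC(=O)C1C | intermediate
7 | triphenyl(vinyl)phosphonium bromide | C=C[P+](c1ccccc1)(c1ccccc1)c1ccccc1.[Br-] | starting material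
8 | lithium (3R)-2-methyl-3-(2-methyl-1-oxopropan-2-yl)cyclohexa-1,5-dien-1-olate (not isolated) | [Li]OC1=C(C)[C@H](C(C)(C)C=O)CC=C1 | intermediate
9 | (5S,6S)-6-methyl-5-(2-methyl-1-oxopropan-2-yl)-6-[2-(triphenyl-λ5-phosphanylidene)ethyl]cyclohex-2-en-1-one (not isolated) | O=CC(C)(C)[C@@H]1CC=CC(=O)[C@@]1(C)CC=P(c2ccccc2)(c2ccccc2)c2ccccc2 | intermediate
10 | (4aS,8aS)-5,5,8a-trimethyl-4a,5,8,8a-tetrahydronaphthalen-1(4H)-one | O=C1C=CC[C@H]2C(C)(C)C=CC[C@]12C | intermediate
11 | (2E)-3-methylpent-2-en-4-yn-1-ol | C#C/C(C)=C/CO | starting material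
12 | {[(2E)-3-methylpent-2-en-4-yn-1-yl]oxy}tri(propan-2-yl)silane | C#C/C(C)=C/CO[Si](C(C)C)(C(C)C)C(C)C | intermediate
13 | {[(2E)-3-methylpenta-2,4-dien-1-yl]oxy}tri(propan-2-yl)silane | C=C/C(C)=C/CO[Si](C(C)C)(C(C)C)C(C)C | intermediate
14 | 9-{(3E)-3-methyl-5-[tri(propan-2-yl)silyloxy]pent-3-en-1-yl}-9-borabicyclo[3.3.1]nonane (not isolated) | CC(C)[Si](OC/C=C(C)/CCB1C2CCCC1CCC2)(C(C)C)C(C)C | intermediate
15 | {[(2E)-5-iodo-3-methylpent-2-en-1-yl]oxy}tri(propan-2-yl)silane | ICC/C(C)=C/CO[Si](C(C)C)(C(C)C)C(C)C | intermediate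
16 | {(3E)-3-methyl-5-[tri(propan-2-yl)silyloxy]pent-3-en-1-yl}lithium (not isolated) | [Li]CC/C(C)=C/CO[Si](C(C)C)(C(C)C)C(C)C | intermediate
17 | 15-[tri(propan-2-yl)silyloxy]-17-norlabda-2,7,13E-trien-9-ol (5α-H, 10β-methyl; C9 epimers) | OC1(CC/C(C)=C/CO[Si](C(C)C)(C(C)C)C(C)C)C=CC[C@H]2C(C)(C)C=CC[C@]12C | intermediate
18 | 15-[tri(propan-2-yl)silyloxy]-17-norlabda-2,8,13E-trien-7-one | O=C1C=C(CC/C(C)=C/CO[Si](C(C)C)(C(C)C)C(C)C)[C@@]2(C)CC=CC(C)(C)[C@@H]2C1 | intermediate
19 | 15-[tri(propan-2-yl)silyloxy]-17-norlabda-8,13E-dien-7-one | O=C1C=C(CC/C(C)=C/CO[Si](C(C)C)(C(C)C)C(C)C)[C@@]2(C)CCCC(C)(C)[C@@H]2C1 | intermediate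
20 | 8,9-epoxy-15-[tri(propan-2-yl)silyloxy]-17-norlabd-13E-en-7-one (epoxide epimers) | O=C1C2OC2(CC/C(C)=C/CO[Si](C(C)C)(C(C)C)C(C)C)[C@@]3(C)CCCC(C)(C)[C@@H]3C1 | intermediate
21 | 9-hydroxy-8-methoxy-15-[tri(propan-2-yl)silyloxy]-17-norlabd-13E-en-7-one (not isolated) | O=C1C(OC)C(O)(CC/C(C)=C/CO[Si](C(C)C)(C(C)C)C(C)C)[C@@]2(C)CCCC(C)(C)[C@@H]2C1 | intermediate
22 | 8-methoxy-15-[tri(propan-2-yl)silyloxy]-17-norlabda-8,13E-dien-7-one | O=C1C(OC)=C(CC/C(C)=C/CO[Si](C(C)C)(C(C)C)C(C)C)[C@@]2(C)CCCC(C)(C)[C@@H]2C1 | intermediate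
23 | 8-methoxy-15-[tri(propan-2-yl)silyloxy]-17-norlabda-8,13E-dien-7β-ol (not isolated) | O[C@H]1C[C@H]2C(C)(C)CCC[C@]2(C)C(CC/C(C)=C/CO[Si](C(C)C)(C(C)C)C(C)C)=C1OC | intermediate
24 | 7β-hydroxy-15-[tri(propan-2-yl)silyloxy]-17-norlabd-13E-en-8-one (9α-H) | O[C@H]1C[C@H]2C(C)(C)CCC[C@]2(C)[C@@H](CC/C(C)=C/CO[Si](C(C)C)(C(C)C)C(C)C)C1=O | intermediate
25 | 15-[tri(propan-2-yl)silyloxy]labd-13E-ene-7β,8β-diol (8α-methyl) | O[C@H]1C[C@H]2C(C)(C)CCC[C@]2(C)[C@@H](CC/C(C)=C/CO[Si](C(C)C)(C(C)C)C(C)C)[C@@]1(C)O | intermediate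
26 | 7β-acetoxy-15-[tri(propan-2-yl)silyloxy]labd-13E-en-8β-ol | CC(=O)O[C@H]1C[C@H]2C(C)(C)CCC[C@]2(C)[C@@H](CC/C(C)=C/CO[Si](C(C)C)(C(C)C)C(C)C)[C@@]1(C)O | intermediate
27 | 7β-acetoxylabd-13E-ene-8β,15-diol, (5S,7S,8R,9R,10S) | CC(=O)O[C@H]1C[C@H]2C(C)(C)CCC[C@]2(C)[C@@H](CC/C(C)=C/CO)[C@@]1(C)O | target

Total step count: 15. Longest linear sequence: 12 steps (steps 1–3 and 7–15, from 1 to 27); steps 4–6 make the side-chain iodide 15.

Steps most likely to fail

Step 3. The C10 enolate may fragment by retro-Michael loss of the stabilised aldehyde enolate (driven by aromatisation to a cresol), the base or the enolate may attack the aldehyde, or the hindered enolate may add too slowly to the sparingly soluble salt. The fallback sets out from 6 and comes back at 10. The aldehyde of 6 is first methylenated chemoselectively (Ph3P=CH2, THF, −78 °C) to (5R,6RS)-6-methyl-5-(2-methylbut-3-en-2-yl)cyclohex-2-en-1-one F1, which can no longer lose a stabilised carbanion. Kinetic deprotonation (lithium diisopropylamide, THF, −78 °C) and allyl bromide should then give (5S,6S)-6-allyl-6-methyl-5-(2-methylbut-3-en-2-yl)cyclohex-2-en-1-one F2, the allyl group again entering anti to the C5 substituent. Ring-closing metathesis (second-generation Grubbs catalyst, CH2Cl2, 40 °C) closes C2=C3 and gives 10.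

Step 11. Methoxide may open the epoxide too slowly at the hindered C8, so that retro-aldol cleavage of the C8–C9 bond or Favorskii-type ring contraction takes over, or the tertiary C9 hydroxyl may fail to eliminate. The fallback sets out from 20 and comes back at 24. Thiophenol and Et3N (THF/EtOH, rt), a softer and far stronger nucleophile, should convert 20 into 8-phenylthio-15-[tri(propan-2-yl)silyloxy]-17-norlabda-8,13E-dien-7-one F3. Luche reduction (NaBH4, CeCl3·7H2O, MeOH) then gives 8-phenylthio-15-[tri(propan-2-yl)silyloxy]-17-norlabda-8,13E-dien-7β-ol F4, and hydrolysis of the vinyl sulfide (HgCl2, CaCO3, MeCN/H2O) unmasks the C8 ketone to give 24.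

Step 1. The alpha-methyl enone may be too unreactive toward the hindered enol silane, so that hydrolysis of the silane, aldol reaction at the product aldehyde or acid-induced isomerisation of the isopropenyl group competes. The fallback sets out from 1 and comes back at 4. Isobutyraldehyde N,N-dimethylhydrazone is lithiated (lithium diisopropylamide, THF) and converted into its cuprate (CuI·SMe2). Conjugate addition to 1, again anti to the isopropenyl group, should give (2RS,3R,5R)-3-[1-(2,2-dimethylhydrazinylidene)-2-methylpropan-2-yl]-2-methyl-5-(prop-1-en-2-yl)cyclohexan-1-one F5, and hydrolysis (aqueous oxalic acid, Et2O) gives 4.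

Further compounds
F1 | step 3 | (5R,6RS)-6-methyl-5-(2-methylbut-3-en-2-yl)cyclohex-2-en-1-one | C=CC(C)(C)[C@@H]1CC=CC(=O)C1C
F2 | step 3 | (5S,6S)-6-allyl-6-methyl-5-(2-methylbut-3-en-2-yl)cyclohex-2-en-1-one | C=CC(C)(C)[C@@H]1CC=CC(=O)[C@@]1(C)CC=C
F3 | step 11 | 8-phenylthio-15-[tri(propan-2-yl)silyloxy]-17-norlabda-8,13E-dien-7-one | O=C1C(Sc2ccccc2)=C(CC/C(C)=C/CO[Si](C(C)C)(C(C)C)C(C)C)[C@@]3(C)CCCC(C)(C)[C@@H]3C1
F4 | step 11 | 8-phenylthio-15-[tri(propan-2-yl)silyloxy]-17-norlabda-8,13E-dien-7β-ol | O[C@H]1C[C@H]2C(C)(C)CCC[C@]2(C)C(CC/C(C)=C/CO[Si](C(C)C)(C(C)C)C(C)C)=C1Sc3ccccc3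
F5 | step 1 | (2RS,3R,5R)-3-[1-(2,2-dimethylhydrazinylidene)-2-methylpropan-2-yl]-2-methyl-5-(prop-1-en-2-yl)cyclohexan-1-one | C=C(C)[C@@H]1C[C@@H](C(C)(C)C=NN(C)C)C(C)C(=O)C1
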